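At the last reading, 30.0 h, the electrophile in Monday's and Thursday's flasks has levelled off far from zero, so ask what one more portion of nucleophile buys.

| setting | Monday's | Thursday's | grey | teal |
|---|---|---|---|---|
| electrophile | 0.18 M | 0.18 M | 0.18 M | 0.18 M |
| nucleophile | 0.24 M | 0.22 M | 0.250 M | 0.190 M |
| protic impurity | 0.18 M | 0.18 M | 0.180 M | 0.180 M |
| remark | run made earlier | run made earlier |  |  |
| time |  |  | 40 h | 40 h |

| run | time / h | electrophile / % | target / % |
|---|---|---|---|
| Monday's | 2.50 | 75.6 | 25.6 |
| Monday's | 5.00 | 68.1 | 34.3 |
| Monday's | 12.0 | 59.3 | 39.5 |
| Monday's | 30.0 | 58.8 | 42.1 |
| Thursday's | 4.00 | 72.6 | 28.0 |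
| Thursday's | 10.0 | 63.1 | 35.5 |
| Thursday's | 20.0 | 59.6 | 35.9 |
| Thursday's | 30.0 | 61.7 | 38.7 |

(readings scatter by 1 percentage point)

- part of the electrophile that has reacted at the end, grey
- part of the electrophile that has reacted at the end, teal
- what raising the concentration of nucleophile from its lowest to its highest value here does to the part of the electrophile that has reacted (changes below 5 percentage points count as none) (it falls / no change / it rises)

Work with fractions left. Average the electrophile reading with what the target reading leaves: 58.4% of the charge in Monday's flask, 61.5% in Thursday's. Assume each electrophile reacted took two nucleophiles, one to react and one to hold the acid set free as protonated nucleophile, and the protic impurity took the remainder. That leaves 50.0% of the impurity on Monday and 54.8% on Thursday. Both meet the same nucleophile, so the logarithms of their fractions left should keep a fixed ratio, the selectivity factor: 0.776 and 0.808, mean 0.792.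

Now take the first way. With equal charges of electrophile and impurity, each further bit of electrophile reacted costs two nucleophiles and draws 1.10 more into the impurity. So the return is 0.322: the part of the electrophile charge that reacts per extra equivalent of nucleophile.

The second way compares the two runs directly and reads 0.283. They part, but that gap needs to shift by just 0.43 percentage points to close it, less than the scatter of one reading. The small difference between two noisy levels is the weak way, so keep the first. From the nearest runs I get 43.4% for grey and 33.1% for teal.

The forecast says 43% and 33.5%, so it rises, holding that “both should be at their plateau”. Its grey figure stands 0.40 points below mine, its teal figure 0.40 points above.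

The flask gives 43.6% for grey and 33.0% for teal, so going from teal's nucleophile charge to grey's, it rises, by 11 points, under this scheme:

    crystals ⇌ target, rate k1*(cs1 - [target]) while solid is left; crystals form when [target] > cs1 (solubility = 6.30 mM, k = 0.00810 /min)
    nucleophile + protic impurity → quenched reagent (k = 0.0160 /M/min)
    acid set free + target → side product (k = 3.90 × 10⁻⁴ /M/min)
    electrophile + nucleophile → acid set free + target (k = 0.0120 /M/min)
    nucleophile + acid set free ⇌ protonated nucleophile, settled at all times (K = 39000 /M)

Nucleophile is the limiting reagent: at 40.0 h, 0.206% of its charge stands free in grey and 0.193% in teal. Carry the return down from teal to the neighbour flask charged with 0.15 M of nucleophile: it gives 25.9%, and that flask stands at 26.1%.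

(The runs were generated by integration with made-up constants, noise included.)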